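**Retrosynthetic overview**
1. The target is an 8,6''-linked biflavone. The acacetin half (benzo ring A, pyranone ring C, 4-methoxyphenyl ring B) is joined through C8, the carbon next to C8a–O1. The genkwanin half (benzo ring D, pyranone ring F, 4-hydroxyphenyl ring E) is joined through C6'', the carbon between C5''–OH and C7''–OMe and para to C8a''–O1''. The strategy rests on this feature: the halves differ only in which ring oxygen (on C8a or on C8a'') becomes the pyranone oxygen and in the aryl group at C2 and C2'', so one aroyl ester on each of these two oxygens fixes both differences.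
2. End game: rings C and F are closed together by cyclodehydration of a bis(1,3-diketone) through the C8a and C8a'' phenols, followed by O-debenzylation and removal of the C5'' methyl group.
3. Key disconnection: C2–C3 and C2''–C3'' are formed in one flask by a twofold Baker–Venkataraman O-to-C aroyl shift in a 3,3'-diacetylbiphenyl bis-ester (4-methoxybenzoate on O–C8a, 4-benzyloxybenzoate on O–C8a'').
4. The bis-ester comes from a Suzuki–Miyaura coupling (bond C8–C6'') of a ring A iodo ester with a ring D boronate ester, each already carrying its own aroyl group.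
5. Ring A comes from phloroacetophenone by iodination ortho to the chelated phenol. Ring D is built from symmetrical 2-bromo-1,3-dimethoxybenzene, because direct halogenation of 2-hydroxy-4,6-dimethoxyacetophenone goes ortho to the phenol and would lead to an 8''-linked half.

Key step: step 9

Assumption: the target string carries no axial descriptor, so the hindered C8–C6'' biaryl axis is made without stereocontrol (racemic).

**Route**

Step 1
Reactants: 1 2,4,6-trihydroxyacetophenone (phloroacetophenone)
Product: 2 1-[2,4-bis(benzyloxy)-6-hydroxyphenyl]ethanone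
Conditions: BnBr (2.1 equiv), K2CO3, DMF, rt
Reagents that add atoms: benzyl bromide BrCc1ccccc1
Why: Williamson etherification: the C4 hydroxyl and one of the two equivalent ortho hydroxyls are alkylated, while the remaining ortho hydroxyl is held in a hydrogen bond to the acetyl carbonyl and should stay free with a carbonate base and two equivalents of halide.

Step 2
Reactants: 2 1-[2,4-bis(benzyloxy)-6-hydroxyphenyl]ethanone
Product: 3 1-[4,6-bis(benzyloxy)-2-hydroxy-3-iodophenyl]ethanone
Conditions: N-iodosuccinimide (1.05 equiv), TFA (cat.), MeCN/CH2Cl2, 0 °C to rt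
Reagents that add atoms: N-iodosuccinimide O=C1CCC(=O)N1I
Why: Electrophilic aromatic iodination, expected at C3 (ortho to the free chelated phenol and para to the C6 ether) and not at C5, which lies between two benzyloxy groups; this is the usual orientation for 2-hydroxy-4,6-dialkoxyacetophenones and puts iodine on the future C8 (to be confirmed by NOE contacts of the remaining ring proton to both OCH2Ph groups).

Step 3
Reactants: 3 1-[4,6-bis(benzyloxy)-2-hydroxy-3-iodophenyl]ethanone; 4 4-methoxybenzoyl chloride
Product: 5 2-acetyl-3,5-bis(benzyloxy)-6-iodophenyl 4-methoxybenzoate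
Conditions: pyridine, DMAP (cat.), 60 °C
Reagents that add atoms: none
Why: DMAP-catalysed O-acylation (esterification) of the hindered, chelated phenol under conditions too weakly basic to enolise the ketone, so the ester that will deliver ring B sits on the future O1.

Step 4
Reactants: 6 2-bromo-1,3-dimethoxybenzene
Product: 8 4-bromo-3,5-dimethoxyphenol, via pinacol boronate 7 (not isolated)
Conditions: [Ir(OMe)(cod)]2 (1.5 mol%), 4,4'-di-tert-butyl-2,2'-bipyridine (3 mol%), B2pin2 (0.6 equiv), THF, 80 °C; then 30% H2O2, aq. NaOH, 0 °C; acidify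
Reagents that add atoms: bis(pinacolato)diboron CC1(C)OB(OC1(C)C)B1OC(C)(C)C(C)(C)O1 (boryl group of 7); hydrogen peroxide OO (phenol oxygen of 8)
Why: Sterically governed iridium-catalysed C–H borylation takes the only C–H without an ortho substituent (C5), and oxidation of the C–B bond then gives the phenol at the same carbon; the aryl bromide is inert to both operations and the symmetry of 6 makes the outcome regiochemically unambiguous.

Step 5
Reactants: 8 4-bromo-3,5-dimethoxyphenol
Product: 10 1-(3-bromo-6-hydroxy-2,4-dimethoxyphenyl)ethanone, via aryl acetate 9 (not isolated)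
Conditions: Ac2O (1.5 equiv), BF3·OEt2 (3 equiv), 70 °C; then aq. NaOAc
Reagents that add atoms: acetic anhydride CC(=O)OC(C)=O
Why: O-acetylation followed by BF3-mediated Fries rearrangement: the acyl group can only enter one of the two equivalent positions ortho to the phenol (para is blocked by bromine), so bromine ends between the two methoxy groups and para to the chelated phenol, the pattern that halogenation of the parent ketone would not give.

Step 6
Reactants: 10 1-(3-bromo-6-hydroxy-2,4-dimethoxyphenyl)ethanone; 11 4-(benzyloxy)benzoyl chloride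
Product: 12 2-acetyl-4-bromo-3,5-dimethoxyphenyl 4-(benzyloxy)benzoate
Conditions: Et3N, DMAP (cat.), CH2Cl2, rt
Reagents that add atoms: none
Why: DMAP-catalysed esterification of the chelated phenol, which places the ester that will deliver ring E on the future O1''.

Step 7
Reactants: 12 2-acetyl-4-bromo-3,5-dimethoxyphenyl 4-(benzyloxy)benzoate
Product: 13 2-acetyl-3,5-dimethoxy-4-(4,4,5,5-tetramethyl-1,3,2-dioxaborolan-2-yl)phenyl 4-(benzyloxy)benzoate
Conditions: pinacolborane (2 equiv), PdCl2(MeCN)2 (3 mol%), SPhos (12 mol%), Et3N (3 equiv), 1,4-dioxane, 90 °C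
Reagents that add atoms: pinacolborane CC1(C)OBOC1(C)C
Why: Palladium-catalysed borylation of the aryl bromide with pinacolborane (Miyaura-type borylation), for which the SPhos ligand is suited to electron-rich bromides with two ortho alkoxy groups; triethylamine is too weak a base to start the acyl shift, and the ketone and ester should be tolerated.

Step 8
Reactants: 5 2-acetyl-3,5-bis(benzyloxy)-6-iodophenyl 4-methoxybenzoate; 13 2-acetyl-3,5-dimethoxy-4-(4,4,5,5-tetramethyl-1,3,2-dioxaborolan-2-yl)phenyl 4-(benzyloxy)benzoate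
Product: 14 3,3'-diacetyl-4,6-bis(benzyloxy)-2',6'-dimethoxybiphenyl-2,4'-diyl 2-(4-methoxybenzoate) 4'-[4-(benzyloxy)benzoate] (the biaryl bis-ester; unprimed ring = ring A, primed ring = ring D)
Conditions: Pd2(dba)3 (3 mol%), SPhos (12 mol%), K3PO4 (powdered, 3 equiv), toluene, 100 °C
Reagents that add atoms: none
Why: Suzuki–Miyaura cross-coupling; SPhos-ligated zerovalent palladium is among the systems that form tetra-ortho-substituted biaryls, the aryl iodide undergoes oxidative addition readily, and powdered phosphate in toluene should spare the two hindered aryl esters (an early acyl shift, should it occur, would still stay in its own ring).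

Step 9
Reactants: 14 the biaryl bis-ester
Product: 15 1-[4,6-bis(benzyloxy)-2-hydroxy-3-(3-{3-[4-(benzyloxy)phenyl]-3-oxopropanoyl}-4-hydroxy-2,6-dimethoxyphenyl)phenyl]-3-(4-methoxyphenyl)propane-1,3-dione (the biaryl bis(1,3-diketone) with free C8a and C8a'' phenols)
Conditions: LiN(SiMe3)2 (6 equiv), THF (0.02 M), −78 °C to 0 °C; then 1 M HCl
Reagents that add atoms: none
Why: Excess LiN(SiMe3)2 converts both acetyl groups into lithium enolates, and each enolate carbon adds to the carbonyl of the aroyl ester on the neighbouring ring oxygen through a six-membered cyclic tetrahedral intermediate whose collapse expels the phenoxide and leaves the 1,3-diketonate, so C2–C3 and C2''–C3'' are formed and the C8a and C8a'' oxygens are set free. This is the Baker–Venkataraman rearrangement, run here twice in one molecule, as practised on 2-aroyloxy-4,6-dialkoxyacetophenones including 3-substituted ones. No ring is closed in this step (the cyclic intermediate reopens), but both later closures are fixed, because in each ring the only free phenol is the one that carried the ester: next to the biaryl bond in ring A (8-linkage) and para to it in ring D (6''-linkage). No stereocentre is created and the biaryl axis is not controlled. The selectivity required is that each aroyl group stays in its own ring and is not lost: the ortho acetyl/ester pairs allow the six-membered transfer, crossover between the rings would need a nine-membered or larger transition state, every other oxygen is an ether, and a non-nucleophilic amide base at low temperature and moderate dilution should avoid ester cleavage and intermolecular Claisen condensation. Two equivalents of base per arm are consumed because the diketone and the phenol formed are both deprotonated, which also drives each transfer to completion.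

Step 10
Reactants: 15 the biaryl bis(1,3-diketone)
Product: 16 5,7-bis(benzyloxy)-8-{2-[4-(benzyloxy)phenyl]-5,7-dimethoxy-4-oxo-4H-chromen-6-yl}-2-(4-methoxyphenyl)-4H-chromen-4-one
Conditions: TsOH·H2O (20 mol%), toluene, 80 °C
Reagents that add atoms: none
Why: Acid-catalysed cyclodehydration: each free phenol adds to the distal ketone of its own diketone (6-exo-trig hemiketal formation) and water is lost to give the 4-pyranone; since the C5 and C5'' oxygens remain ethers under this mild acid, closure can only occur through O–C8a and O–C8a'', so no Wessely–Moser-type isomer can form.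

Step 11
Reactants: 16 the tribenzyl trimethyl biflavone
Product: 17 5,7-dihydroxy-8-[2-(4-hydroxyphenyl)-5,7-dimethoxy-4-oxo-4H-chromen-6-yl]-2-(4-methoxyphenyl)-4H-chromen-4-one
Conditions: H2 (1 atm), 10% Pd/C, THF/MeOH, rt
Reagents that add atoms: none
Why: Catalytic hydrogenolysis cleaves the three benzyl aryl ethers, while the methyl ethers are inert and the conjugated pyranone double bonds should survive at ambient pressure and temperature.

Step 12
Reactants: 17 the 5''-O-methyl biflavone
Product: 18 5,7-dihydroxy-8-[5-hydroxy-2-(4-hydroxyphenyl)-7-methoxy-4-oxo-4H-chromen-6-yl]-2-(4-methoxyphenyl)-4H-chromen-4-one (target)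
Conditions: BCl3 (1 M in CH2Cl2, 8 equiv), CH2Cl2, 0 °C to rt; then MeOH, aq. HCl
Reagents that add atoms: none
Why: Chelation-directed ether cleavage: BCl3 binds the C4'' carbonyl and the peri C5'' methoxy oxygen in a six-membered chelate and chloride removes that methyl group, whereas the C7'' and C4' methoxy groups have no neighbouring carbonyl and should be left untouched.

**Compound list**
1 | 2,4,6-trihydroxyacetophenone (phloroacetophenone) | CC(=O)c1c(O)cc(O)cc1O | starting material
2 | 1-[2,4-bis(benzyloxy)-6-hydroxyphenyl]ethanone | CC(=O)c1c(O)cc(OCc2ccccc2)cc1OCc1ccccc1 | intermediate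
3 | 1-[4,6-bis(benzyloxy)-2-hydroxy-3-iodophenyl]ethanone | CC(=O)c1c(O)c(I)c(OCc2ccccc2)cc1OCc1ccccc1 | intermediate
4 | 4-methoxybenzoyl chloride | COc1ccc(cc1)C(=O)Cl | starting material
5 | 2-acetyl-3,5-bis(benzyloxy)-6-iodophenyl 4-methoxybenzoate | CC(=O)c1c(OCc2ccccc2)cc(OCc2ccccc2)c(I)c1OC(=O)c1ccc(OC)cc1 | intermediate
6 | 2-bromo-1,3-dimethoxybenzene | COc1cccc(OC)c1Br | starting material
7 | 2-(4-bromo-3,5-dimethoxyphenyl)-4,4,5,5-tetramethyl-1,3,2-dioxaborolane | COc1cc(cc(OC)c1Br)B1OC(C)(C)C(C)(C)O1 | intermediate (not isolated)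
8 | 4-bromo-3,5-dimethoxyphenol | COc1cc(O)cc(OC)c1Br | intermediate
9 | 4-bromo-3,5-dimethoxyphenyl acetate | CC(=O)Oc1cc(OC)c(Br)c(OC)c1 | intermediate (not isolated)
10 | 1-(3-bromo-6-hydroxy-2,4-dimethoxyphenyl)ethanone | CC(=O)c1c(O)cc(OC)c(Br)c1OC | intermediate
11 | 4-(benzyloxy)benzoyl chloride | O=C(Cl)c1ccc(OCc2ccccc2)cc1 | starting material
12 | 2-acetyl-4-bromo-3,5-dimethoxyphenyl 4-(benzyloxy)benzoate | CC(=O)c1c(OC)c(Br)c(OC)cc1OC(=O)c1ccc(OCc2ccccc2)cc1 | intermediate
13 | 2-acetyl-3,5-dimethoxy-4-(4,4,5,5-tetramethyl-1,3,2-dioxaborolan-2-yl)phenyl 4-(benzyloxy)benzoate | CC(=O)c1c(OC)c(B2OC(C)(C)C(C)(C)O2)c(OC)cc1OC(=O)c1ccc(OCc2ccccc2)cc1 | intermediate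
14 | 3,3'-diacetyl-4,6-bis(benzyloxy)-2',6'-dimethoxybiphenyl-2,4'-diyl 2-(4-methoxybenzoate) 4'-[4-(benzyloxy)benzoate] | CC(=O)c1c(OCc2ccccc2)cc(OCc2ccccc2)c(-c2c(OC)cc(OC(=O)c3ccc(OCc4ccccc4)cc3)c(C(C)=O)c2OC)c1OC(=O)c1ccc(OC)cc1 | intermediate (key-step precursor)
15 | biaryl bis(1,3-diketone) with free C8a and C8a'' phenols | COc1ccc(cc1)C(=O)CC(=O)c1c(OCc2ccccc2)cc(OCc2ccccc2)c(-c2c(OC)cc(O)c(C(=O)CC(=O)c3ccc(OCc4ccccc4)cc3)c2OC)c1O | intermediate (key-step product)
16 | 5,7-bis(benzyloxy)-8-{2-[4-(benzyloxy)phenyl]-5,7-dimethoxy-4-oxo-4H-chromen-6-yl}-2-(4-methoxyphenyl)-4H-chromen-4-one | COc1ccc(-c2cc(=O)c3c(OCc4ccccc4)cc(OCc4ccccc4)c(-c4c(OC)cc5oc(-c6ccc(OCc7ccccc7)cc6)cc(=O)c5c4OC)c3o2)cc1 | intermediate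
17 | 5,7-dihydroxy-8-[2-(4-hydroxyphenyl)-5,7-dimethoxy-4-oxo-4H-chromen-6-yl]-2-(4-methoxyphenyl)-4H-chromen-4-one | COc1ccc(-c2cc(=O)c3c(O)cc(O)c(-c4c(OC)cc5oc(-c6ccc(O)cc6)cc(=O)c5c4OC)c3o2)cc1 | intermediate
18 | 5,7-dihydroxy-8-[5-hydroxy-2-(4-hydroxyphenyl)-7-methoxy-4-oxo-4H-chromen-6-yl]-2-(4-methoxyphenyl)-4H-chromen-4-one | COc1ccc(-c2cc(=O)c3c(O)cc(O)c(-c4c(OC)cc5oc(-c6ccc(O)cc6)cc(=O)c5c4O)c3o2)cc1 | target

**Step count**
Total: 12 steps. Longest linear sequence: 9 steps (steps 4 to 12, from 6 to 18).

**Steps most likely to fail**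

1. Step 8 (Suzuki coupling of the two ester-bearing halves). Transmetalation or reductive elimination may stall because four ortho substituents surround the new bond, the boronate may protodeboronate, and the base may cleave or shift the aryl esters before coupling. Fallback: the biaryl bond is made before any ester is present. Bromophenol 10 is converted with MOMCl and iPr2NEt in CH2Cl2 into 1-[3-bromo-2,4-dimethoxy-6-(methoxymethoxy)phenyl]ethanone F1, which is borylated under the conditions of step 7 to the pinacol boronate F2. F2 is coupled with the free iodophenol 3 under aqueous conditions (Pd(OAc)2, SPhos, K3PO4, toluene/H2O, 90 °C) to the biaryl mono-phenol F3, in which the ring A phenol is free and the ring D phenol is masked. Acylation of F3 with 4 (pyridine, DMAP) gives the mono-ester F4, mild acid (HCl, THF/iPrOH, 40 °C) removes the methoxymethyl group to give the phenol ester F5, and acylation with 11 (Et3N, DMAP) returns to the route at 14.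

2. Step 9 (twofold acyl shift). The second transfer may be slow in the crowded biaryl, the hindered ring A ester may be cleaved instead of transferred, or intermolecular Claisen condensation may scramble the aroyl groups. Fallback: each shift is run on its monomer and the biaryl bond is made between two flavones. Iodo ester 5 with LiN(SiMe3)2 in THF should give the iodo diketone F6, which is cyclodehydrated (TsOH, toluene) to the 8-iodoflavone F7. Bromo ester 12 gives in the same way the bromo diketone F8 and the 6-bromoflavone F9, which is borylated (pinacolborane, PdCl2(MeCN)2, SPhos, Et3N) to the flavone boronate F10. Suzuki coupling of F7 with F10 (Pd2(dba)3, SPhos, aqueous K3PO4, toluene, 100 °C) returns to the route at 16.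

3. Step 5 (Fries acetylation of the bromophenol). Acid-promoted ipso-protonation at the bromine-bearing carbon, which is activated by two ortho methoxy groups and the para oxygen, could cause bromine loss or migration before the ring is deactivated by the acyl group. Fallback: the acetyl group is brought in without acid. Phenol 8 is ortho-formylated (MgCl2, Et3N, paraformaldehyde, MeCN, reflux) to 3-bromo-6-hydroxy-2,4-dimethoxybenzaldehyde F11. MeMgBr (3 equiv, THF, 0 °C) gives racemic 1-(3-bromo-6-hydroxy-2,4-dimethoxyphenyl)ethanol F12, whose stereocentre is removed when MnO2 in CH2Cl2 oxidises it to the ketone, returning to the route at 10.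

**Further compounds**
F1 | step 8 | 1-[3-bromo-2,4-dimethoxy-6-(methoxymethoxy)phenyl]ethanone | CC(=O)c1c(OCOC)cc(OC)c(Br)c1OC
F2 | step 8 | 1-[2,4-dimethoxy-6-(methoxymethoxy)-3-(4,4,5,5-tetramethyl-1,3,2-dioxaborolan-2-yl)phenyl]ethanone | CC(=O)c1c(OCOC)cc(OC)c(B2OC(C)(C)C(C)(C)O2)c1OC
F3 | step 8 | 3,3'-diacetyl-4,6-bis(benzyloxy)-2',6'-dimethoxy-4'-(methoxymethoxy)biphenyl-2-ol | CC(=O)c1c(OCc2ccccc2)cc(OCc2ccccc2)c(-c2c(OC)cc(OCOC)c(C(C)=O)c2OC)c1O
F4 | step 8 | 3,3'-diacetyl-4,6-bis(benzyloxy)-2',6'-dimethoxy-4'-(methoxymethoxy)biphenyl-2-yl 4-methoxybenzoate | CC(=O)c1c(OCc2ccccc2)cc(OCc2ccccc2)c(-c2c(OC)cc(OCOC)c(C(C)=O)c2OC)c1OC(=O)c1ccc(OC)cc1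
F5 | step 8 | 3,3'-diacetyl-4,6-bis(benzyloxy)-4'-hydroxy-2',6'-dimethoxybiphenyl-2-yl 4-methoxybenzoate | CC(=O)c1c(OCc2ccccc2)cc(OCc2ccccc2)c(-c2c(OC)cc(O)c(C(C)=O)c2OC)c1OC(=O)c1ccc(OC)cc1
F6 | step 9 | 1-[4,6-bis(benzyloxy)-2-hydroxy-3-iodophenyl]-3-(4-methoxyphenyl)propane-1,3-dione | COc1ccc(cc1)C(=O)CC(=O)c1c(O)c(I)c(OCc2ccccc2)cc1OCc1ccccc1
F7 | step 9 | 5,7-bis(benzyloxy)-8-iodo-2-(4-methoxyphenyl)-4H-chromen-4-one | COc1ccc(-c2cc(=O)c3c(OCc4ccccc4)cc(OCc4ccccc4)c(I)c3o2)cc1
F8 | step 9 | 1-[4-(benzyloxy)phenyl]-3-(3-bromo-6-hydroxy-2,4-dimethoxyphenyl)propane-1,3-dione | O=C(CC(=O)c1c(O)cc(OC)c(Br)c1OC)c1ccc(OCc2ccccc2)cc1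
F9 | step 9 | 2-[4-(benzyloxy)phenyl]-6-bromo-5,7-dimethoxy-4H-chromen-4-one | COc1cc2oc(-c3ccc(OCc4ccccc4)cc3)cc(=O)c2c(OC)c1Br
F10 | step 9 | 2-[4-(benzyloxy)phenyl]-5,7-dimethoxy-6-(4,4,5,5-tetramethyl-1,3,2-dioxaborolan-2-yl)-4H-chromen-4-one | COc1cc2oc(-c3ccc(OCc4ccccc4)cc3)cc(=O)c2c(OC)c1B1OC(C)(C)C(C)(C)O1
F11 | step 5 | 3-bromo-6-hydroxy-2,4-dimethoxybenzaldehyde | O=Cc1c(O)cc(OC)c(Br)c1OC
F12 | step 5 | 1-(3-bromo-6-hydroxy-2,4-dimethoxyphenyl)ethanol (racemic) | CC(O)c1c(O)cc(OC)c(Br)c1OC
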